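**Retrosynthetic overview**
1. The target (20) comes from one hydride reduction of 19/18, which carries the two CH2OH groups as an aldehyde (masked as its dimethyl acetal) and a methyl ester, and the cis-diol as a cyclic carbonate.
2. The trans-2,3-dihydrobenzofuran 18 comes from the 2H-chromene 17 by an iodine(III)-induced ring contraction (1,2-aryl shift from C4 to C3), which relays the C2 configuration to C3.
3. Chromene 17 comes from Au-catalysed hydroarylation of aryl propargyl ether 16, which comes from phenol 6 and propargylic acetate 15 by a catalyst-controlled Cu propargylic etherification that sets C2.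
4. Acetate 15 comes from dienal 10 (Diels–Alder/elimination) by Jacobsen epoxidation, Pd/CO2 conversion to the cis-carbonate and ethynyl Grignard addition; phenol 6 comes from catechol, MeI and acrolein dimethyl acetal.
5. Ring order: cyclohexene (Diels–Alder), then cyclic carbonate, then pyran (chromene), then contraction of the pyran to the dihydrofuran.

Assumption: MeI, NIS, mCPBA, CO2, Ac2O, MeOH and water are treated as reagents, not starting materials; the facial sense of the chiral catalyst in step 5 is assigned by analogy, and the antipodal ligand is used if an assay shows the opposite; in step 8, the enantiomer of the ligand that delivers 16 is fixed by assay.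

**Step 1**
Reactants: 1 catechol
Product: 2 guaiacol (2-methoxyphenol)
Conditions: MeI (0.9 equiv), K2CO3, acetone, reflux; catechol in excess, washed out with water
Reagents that add atoms: iodomethane, CI
Why: Williamson mono-O-methylation; the excess of diol keeps dimethylation low.

**Step 2**
Reactants: 2 guaiacol
Product: 3 4-iodo-2-methoxyphenol
Conditions: NIS, TFA (cat.), MeCN, 0 °C
Reagents that add atoms: N-iodosuccinimide, O=C1CCC(=O)N1I
Why: Electrophilic aromatic iodination goes para to the free OH, the strongest director.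

**Step 3**
Reactants: 3 4-iodo-2-methoxyphenol; 4 3,3-dimethoxyprop-1-ene (acrolein dimethyl acetal)
Product: 6 methyl 3-(4-hydroxy-3-methoxyphenyl)propanoate, via ketene dimethyl acetal 5 (not isolated)
Conditions: Pd(OAc)2 (3 mol %), nBu4NOAc, K2CO3, KCl, DMF, 90 °C; then 1 M HCl work-up
Reagents that add atoms: water, O
Why: Heck arylation of the acetal alkene; β-hydride elimination toward the acetal carbon gives the ketene acetal, which hydrolyses to the saturated methyl ester.

**Step 4**
Reactants: 7 (E)-buta-1,3-dien-1-yl acetate (the E isomer of the commercial E/Z mixture reacts); 8 acrolein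
Product: 10 cyclohexa-1,3-diene-1-carbaldehyde, via 2-acetoxycyclohex-3-ene-1-carbaldehyde 9 (not isolated)
Conditions: toluene, BHT (cat.), 90 °C, sealed tube; then DBU, CH2Cl2, 0 °C
Reagents that add atoms: none
Why: Diels–Alder reaction with "ortho" regiochemistry, then E1cB loss of acetic acid from the β-acetoxy aldehyde gives the conjugated dienal.

**Step 5**
Reactants: 10 cyclohexa-1,3-diene-1-carbaldehyde
Product: 11 (1S,6R)-7-oxabicyclo[4.1.0]hept-2-ene-3-carbaldehyde
Conditions: (S,S)-Jacobsen Mn(salen)Cl (5 mol %), mCPBA, NMO, CH2Cl2, −78 °C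
Reagents that add atoms: mCPBA, OOC(=O)c1cccc(Cl)c1
Why: Jacobsen–Katsuki epoxidation; the Mn-oxo species takes the conjugated cis-disubstituted γ,δ-alkene rather than the electron-poor trisubstituted enal alkene, and side-on approach to the salen (as with indene giving the 1S,2R oxide) sets both epoxide carbons.

**Step 6**
Reactants: 11 (1S,6R)-7-oxabicyclo[4.1.0]hept-2-ene-3-carbaldehyde
Product: 12 (3aS,7aR)-2-oxo-3a,6,7,7a-tetrahydro-1,3-benzodioxole-5-carbaldehyde (cis-fused cyclic carbonate)
Conditions: Pd(PPh3)4 (3 mol %), CO2 (1 atm), THF, 0 to 23 °C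
Reagents that add atoms: carbon dioxide, O=C=O
Why: Pd(0)-catalysed CO2 insertion into a vinyl epoxide (π-allyl chemistry); ionisation with inversion and intramolecular carbonate attack with a second inversion give net retention at the allylic carbon, hence the cis-diol as its carbonate.

**Step 7**
Reactants: 12 carbonate aldehyde; 13 ethynylmagnesium bromide
Product: 15 1-[(3aS,7aR)-2-oxo-3a,6,7,7a-tetrahydro-1,3-benzodioxol-5-yl]prop-2-yn-1-yl acetate (both epimers at C1, about 1:1), via bromomagnesium propargylic alkoxide 14 (not isolated)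
Conditions: THF, −78 °C; then Ac2O, DMAP (cat.), −78 to 0 °C
Reagents that add atoms: acetic anhydride, CC(=O)OC(C)=O
Why: Grignard 1,2-addition to the enal is much faster than attack on the carbonate at −78 °C, and the alkoxide is acetylated in situ; the new centre is left unselective on purpose because step 8 is stereoconvergent.

**Step 8**
Reactants: 15 propargylic acetate (epimer mixture); 6 methyl 3-(4-hydroxy-3-methoxyphenyl)propanoate
Product: 16 methyl 3-[3-methoxy-4-({(1S)-1-[(3aS,7aR)-2-oxo-3a,6,7,7a-tetrahydro-1,3-benzodioxol-5-yl]prop-2-yn-1-yl}oxy)phenyl]propanoate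
Conditions: Cu(MeCN)4BF4 (5 mol %), Ph-pybox (6 mol %) of the appropriate hand, iPr2NEt (1.2 equiv), PhCF3, −20 °C
Reagents that add atoms: none
Why: Proposed new method: Cu(I)–pybox-catalysed stereoconvergent propargylic etherification of a 1-alkenyl (not aryl) propargylic acetate with a phenol, in which the Cu acetylide loses acetate to give a Cu–allenylidene that is planar at Cγ (so both epimers of 15 converge) and the phenoxide adds to Cγ on the face left open by the pybox phenyl groups, setting the 1S ether centre under catalyst control; attack at the vinylogous ring carbon is disfavoured because it is secondary and flanked by the carbonate C–O bond; the closest known reaction type is Cu–pybox asymmetric propargylic amination/etherification of 1-aryl propargylic esters via copper allenylidenes.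

**Step 9**
Reactants: 16 aryl propargyl ether
Product: 17 methyl 3-{(2S)-8-methoxy-2-[(3aS,7aR)-2-oxo-3a,6,7,7a-tetrahydro-1,3-benzodioxol-5-yl]-2H-chromen-6-yl}propanoate
Conditions: JohnPhosAu(MeCN)SbF6 (2 mol %), CH2Cl2, 23 °C
Reagents that add atoms: none
Why: Gold(I)-catalysed 6-endo-dig intramolecular hydroarylation at the only free ortho position; the C–O stereocentre is not touched.

**Step 10**
Reactants: 17 2H-chromene
Product: 18 methyl 3-{(2S,3S)-3-(dimethoxymethyl)-7-methoxy-2-[(3aS,7aR)-2-oxo-3a,6,7,7a-tetrahydro-1,3-benzodioxol-5-yl]-2,3-dihydro-1-benzofuran-5-yl}propanoate (2,3-trans)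
Conditions: PhI(OH)OTs (1.2 equiv), MeOH, 3 Å MS, −20 to 0 °C
Reagents that add atoms: methanol, CO
Why: Iodine(III)-mediated oxidative ring contraction of a benzo-fused cycloalkene; the iodane adds to C3 anti to the C2 substituent and MeOH to C4, then the equatorial C3–I bond, anti-periplanar to C4–C4a, leaves with a 1,2-aryl shift (inversion at C3) to a methoxy-oxocarbenium ion trapped as the acetal, which gives the 2,3-trans product; the doubly oxygen-deactivated cyclohexene alkene is much less nucleophilic than the chromene alkene.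

**Step 11**
Reactants: 18 acetal
Product: 20 target, via aldehyde 19 (not isolated)
Conditions: 1 M HCl, THF, 23 °C, extractive work-up; then LiAlH4 (excess), THF, 0 °C
Reagents that add atoms: water, O
Why: Acetal hydrolysis (the epimerisable C3 stays in the more stable trans arrangement), then hydride reduction of aldehyde, methyl ester and cyclic carbonate in one operation; no stereocentre is touched.

**Compound list**
1 | catechol | Oc1ccccc1O | starting material
2 | guaiacol | COc1ccccc1O | intermediate
3 | 4-iodo-2-methoxyphenol | COc1cc(I)ccc1O | intermediate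
4 | 3,3-dimethoxyprop-1-ene | C=CC(OC)OC | starting material
5 | 4-(3,3-dimethoxyprop-2-en-1-yl)-2-methoxyphenol (ketene dimethyl acetal) | COC(OC)=CCc1ccc(O)c(OC)c1 | intermediate
6 | methyl 3-(4-hydroxy-3-methoxyphenyl)propanoate | COC(=O)CCc1ccc(O)c(OC)c1 | intermediate
7 | (E)-buta-1,3-dien-1-yl acetate | CC(=O)O/C=C/C=C | starting material
8 | acrolein | C=CC=O | starting material
9 | 2-acetoxycyclohex-3-ene-1-carbaldehyde (racemic) | CC(=O)OC1C=CCCC1C=O | intermediate
10 | cyclohexa-1,3-diene-1-carbaldehyde | O=CC1=CC=CCC1 | intermediate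
11 | (1S,6R)-7-oxabicyclo[4.1.0]hept-2-ene-3-carbaldehyde | O=CC1=C[C@H](O2)[C@H]2CC1 | intermediate
12 | (3aS,7aR)-2-oxo-3a,6,7,7a-tetrahydro-1,3-benzodioxole-5-carbaldehyde | O=CC1=C[C@H](O2)[C@H](OC2=O)CC1 | intermediate
13 | ethynylmagnesium bromide | C#C[Mg]Br | starting material
14 | bromomagnesium 1-[(3aS,7aR)-2-oxo-3a,6,7,7a-tetrahydro-1,3-benzodioxol-5-yl]prop-2-yn-1-olate (both C1 epimers) | Br[Mg]OC(C#C)C1=C[C@H](O2)[C@H](OC2=O)CC1 | intermediate
15 | 1-[(3aS,7aR)-2-oxo-3a,6,7,7a-tetrahydro-1,3-benzodioxol-5-yl]prop-2-yn-1-yl acetate (both C1 epimers) | CC(=O)OC(C#C)C1=C[C@H](O2)[C@H](OC2=O)CC1 | intermediate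
16 | methyl 3-[3-methoxy-4-({(1S)-1-[(3aS,7aR)-2-oxo-3a,6,7,7a-tetrahydro-1,3-benzodioxol-5-yl]prop-2-yn-1-yl}oxy)phenyl]propanoate | COc1cc(CCC(=O)OC)ccc1O[C@H](C2=C[C@H](O3)[C@H](OC3=O)CC2)C#C | intermediate
17 | methyl 3-{(2S)-8-methoxy-2-[(3aS,7aR)-2-oxo-3a,6,7,7a-tetrahydro-1,3-benzodioxol-5-yl]-2H-chromen-6-yl}propanoate | COc1cc(CCC(=O)OC)cc2c1O[C@H](C3=C[C@H](O4)[C@H](OC4=O)CC3)C=C2 | intermediate
18 | methyl 3-{(2S,3S)-3-(dimethoxymethyl)-7-methoxy-2-[(3aS,7aR)-2-oxo-3a,6,7,7a-tetrahydro-1,3-benzodioxol-5-yl]-2,3-dihydro-1-benzofuran-5-yl}propanoate | COc1cc(CCC(=O)OC)cc2c1O[C@H](C3=C[C@H](O4)[C@H](OC4=O)CC3)[C@H]2C(OC)OC | intermediate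
19 | methyl 3-{(2S,3S)-3-formyl-7-methoxy-2-[(3aS,7aR)-2-oxo-3a,6,7,7a-tetrahydro-1,3-benzodioxol-5-yl]-2,3-dihydro-1-benzofuran-5-yl}propanoate | COc1cc(CCC(=O)OC)cc2c1O[C@H](C3=C[C@H](O4)[C@H](OC4=O)CC3)[C@H]2C=O | intermediate
20 | (1R,2S)-4-[(2S,3R)-3-(hydroxymethyl)-5-(3-hydroxypropyl)-7-methoxy-2,3-dihydro-1-benzofuran-2-yl]cyclohex-3-ene-1,2-diol | COc1cc(CCCO)cc2c1O[C@H](C1=C[C@H](O)[C@H](O)CC1)[C@H]2CO | target

**Count**
Total steps: 11. Longest linear sequence: 8 (steps 4 to 11); the aryl branch (steps 1 to 3) joins at step 8.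

**Three steps most likely to fail**

Step 8 (the proposed new reaction). It may fail through attack at the vinylogous ring carbon, C-alkylation of the phenol, or low catalyst control. The fallback uses known chemistry and sets out from 12. Zinc–ProPhenol asymmetric alkynylation with trimethylsilylacetylene (Me2Zn, ProPhenol, Ph3PO, toluene, 0 °C) gives (1S)-1-[(3aS,7aR)-2-oxo-3a,6,7,7a-tetrahydro-1,3-benzodioxol-5-yl]-3-(trimethylsilyl)prop-2-yn-1-ol F1. AcOH-buffered TBAF (THF, 0 °C), which spares the carbonate, gives (1R)-1-[(3aS,7aR)-2-oxo-3a,6,7,7a-tetrahydro-1,3-benzodioxol-5-yl]prop-2-yn-1-ol F2; the spatial arrangement is unchanged and only the descriptor changes with loss of silicon. Mitsunobu etherification of F2 with phenol 6 (PPh3, DIAD, toluene, 0 °C) proceeds with inversion and comes back to the route at 16.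

Step 10. Plain trans-addition of two methoxy groups could compete with the aryl shift. The fallback sets out from 17. NBS in wet THF at 0 °C gives, by anti addition on the face away from the C2 substituent, the all-trans bromohydrin methyl 3-{(2R,3S,4R)-3-bromo-4-hydroxy-8-methoxy-2-[(3aS,7aR)-2-oxo-3a,6,7,7a-tetrahydro-1,3-benzodioxol-5-yl]-3,4-dihydro-2H-chromen-6-yl}propanoate F3. AgBF4 in CH2Cl2 at −20 °C then triggers a semipinacol 1,2-aryl shift (equatorial C–Br anti to C4–C4a, hydroxyl push) with no external nucleophile present, and gives aldehyde 19 directly. The fallback comes back at 19, which is reduced with LiAlH4 as in step 11.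

Step 5. The dienal is electron-poor and the epoxy-enal is base-sensitive, so conversion or ee may be poor. The fallback sets out from 10 and moves the oxidation to a later, aldehyde-free substrate. Ethynylmagnesium bromide 13 and then Ac2O give racemic 1-(cyclohexa-1,3-dien-1-yl)prop-2-yn-1-yl acetate F4. Jacobsen epoxidation of its electron-richer cis-diene (same catalyst, mCPBA/NMO, −78 °C) gives 1-[(1S,6R)-7-oxabicyclo[4.1.0]hept-2-en-3-yl]prop-2-yn-1-yl acetate F5. Because Pd(0) would ionise the allylic/propargylic acetate, CO2 is inserted under halide/Lewis-acid catalysis (nBu4NBr, (salen)AlCl, CO2 1 atm, 25 °C); two inversions at the allylic carbon give the cis-carbonate, and the fallback comes back at 15. Any stereochemical leakage from this step is removed after step 8, because the minor isomers are then diastereomers of 16 and can be separated by chromatography.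

**Further compounds**
F1 | step 8 | (1S)-1-[(3aS,7aR)-2-oxo-3a,6,7,7a-tetrahydro-1,3-benzodioxol-5-yl]-3-(trimethylsilyl)prop-2-yn-1-ol | O[C@@H](C1=C[C@H](O2)[C@H](OC2=O)CC1)C#C[Si](C)(C)C
F2 | step 8 | (1R)-1-[(3aS,7aR)-2-oxo-3a,6,7,7a-tetrahydro-1,3-benzodioxol-5-yl]prop-2-yn-1-ol | O[C@@H](C1=C[C@H](O2)[C@H](OC2=O)CC1)C#C
F3 | step 10 | methyl 3-{(2R,3S,4R)-3-bromo-4-hydroxy-8-methoxy-2-[(3aS,7aR)-2-oxo-3a,6,7,7a-tetrahydro-1,3-benzodioxol-5-yl]-3,4-dihydro-2H-chromen-6-yl}propanoate | COc1cc(CCC(=O)OC)cc2c1O[C@H](C3=C[C@H](O4)[C@H](OC4=O)CC3)[C@@H](Br)[C@@H]2O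
F4 | step 5 | 1-(cyclohexa-1,3-dien-1-yl)prop-2-yn-1-yl acetate (racemic) | CC(=O)OC(C#C)C1=CC=CCC1
F5 | step 5 | 1-[(1S,6R)-7-oxabicyclo[4.1.0]hept-2-en-3-yl]prop-2-yn-1-yl acetate (both C1 epimers) | CC(=O)OC(C#C)C1=C[C@H](O2)[C@H]2CC1
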